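5 questions stood on 4 flasks, and I wanted one ratio to carry them.

    D + E.D ⇌ D.E.D, settled at all times (K1 = 8.34 /M, ΔH1 = −12.0 kJ/mol)
    E → J (k2 = 1.18 × 10⁻⁴ /s, Ea2 = 90.0 kJ/mol)
    2 E → E2 (k3 = 0.00164 /M/s, Ea3 = 45.0 kJ/mol)
    E + D ⇌ E.D (K4 = 486 /M, k4 = 8.02 × 10⁻⁴ /M/s, Ea4 = 50.0 kJ/mol, ΔH4 = 22.0 kJ/mol)
    (constants at 0 °C)

| flask | E | D | temperature | time | remark |
|---|---|---|---|---|---|
| Thursday's | 0.10 M | 0.100 M | 0 °C | 4.0 h | everything together at the start |
| Saturday's | 0.10 M (fed, over 2.5 h) | 0.100 M |  | 4.0 h | the addition at −40 °C, then warmed to 0 °C; the feed brings no volume worth counting |
| Wednesday's | 0.10 M (fed, over 2.5 h) | 0.100 M | 0 °C | 4.0 h | all else is in the flask from the start; the feed brings no volume worth counting |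
| Monday's | 0.10 M | 0.100 M (fed, over 2.5 h) | 0 °C | 4.0 h | all else is in the flask from the start; the feed brings no volume worth counting |

- a species is counted by the E in it: one E2 counts as two
- amounts and yields of E.D count D.E.D too
- a doubled species enters its step squared and goes two at a time
- at 0 °C the constants are as listed, elsewhere as the activation energies and enthalpies make them

- the flask that comes out highest in share of E.D in E.D plus J, or "all alike" when all lie within 1.5 percentage points (Thursday's / Saturday's / Wednesday's / Monday's / all alike)
- share of E.D in E.D plus J at the end, Thursday's
- share of E.D in E.D plus J at the end, Saturday's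
- share of E.D in E.D plus J at the end, Wednesday's
- share of E.D in E.D plus J at the end, Monday's

Step 1. At 0 °C, E goes to E.D at the constant of the addition times free D, and to J at its own constant. The two paths are therefore equal at one amount of free D, the constant of the split divided by that of the addition. I called this the even point, 0.147 M. It is a selectivity factor in concentration form: the share of E.D is free D over free D plus the even point. I dropped the way back of the addition, whose constant 1.65 × 10⁻⁶ /s is far smaller than that of the split. With the full charge of D the share came to 40.5%.

Step 2. In Thursday's, pairing to E2 began at 3.28 × 10⁻⁴ /s per E, faster than the two paths together at 1.98 × 10⁻⁴ /s. Integrating both losses sent 59.0% of Thursday's E down the two paths.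

Step 3. Each E.D took one D, and the part held as D.E.D, reckoned at the full charge of D as 45.5%, took a second. The mean of charge and end value gave Thursday's free D as 0.0826 M, and the share fell to 36.0%.

Step 4. The weak link was the full D used in the first pass, so I put the answer back and went round once more. The paths then took 57.4%, free D stood at 0.0850 M, and I committed to 36.6% for Thursday's. In Wednesday's, as in Thursday's, the whole D stands in the flask from the start, so I took Thursday's share for Wednesday's as a guess, without reckoning it.

Step 5. I took Saturday's cold feed as idle, which I assumed and did not reckon. That left 1.50 h warm, so 42.6% of the E took the paths. Free D stayed at 0.0887 M, giving Saturday's 37.6%, higher than Thursday's.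

Step 6. Monday's mean D over the feed was 0.0500 M, which gave 25.4%. But the life of E, 0.623 h, is shorter than the feed, so I expected Monday's to come out below that figure. I chose Saturday's.

The forecast gave Saturday's, with 36.8%, 39%, 35.5% and 20% for Thursday's, Saturday's, Wednesday's and Monday's, and held that "the D.E.D sink only trims free D slightly in every flask".

The flask gave Saturday's, with 36.4%, 38.3%, 36.1% and 18.9% in that order. Monday's mean D over the first 2.5 h read 0.0455 M. Run backward, the even point turned Monday's share into a free D of 0.0343 M, lower than that mean.

For Saturday's with 0.17 M of D, I took off the same shortfall as before. That left 0.159 M of free D and a share of 52.0%. The flask gave 51.5%.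

The constants used here stand for no real mixture; what happens was integrated by code.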